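The C9–C10 bond is made by dearomatization. In ring A the C3 oxygen stands para to the quaternary C10, and C4 carries a methyl group, so ring A is a disguised 2,4-dimethylphenol; C9, flanking the C8 ketone, can be the carbon of a diazoketone. Acid activation of that diazoketone lets the arene carbon para to the hydroxyl capture C9: one operation closes ring B, creates the C10 stereocenter and leaves a 1,4-diene-3,8-dione that already holds both methyls and both ring oxygens. The precursor is the free phenol 1-diazo-4-(3-hydroxy-2,6-dimethylphenyl)butan-2-one, kept as its aryl acetate until the diazoketone is in place.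

Key step: step 6

Numbering: eudesmane numbering is used for the bicyclic compounds (ring A: C1–C5 and C10; ring B: C5–C10; C14 on C10, C15 on C4, C11–C13 on C7). "11,12,13-Trinoreudesmane" is this decalin without the C7 side chain. α is the face opposite the C10 methyl.

Assumption: the sense of induction of the chiral acid in the key step cannot be predicted with confidence. The catalyst enantiomer to be used is the one that favours the drawn configuration.

Remark: the C7 center created in the aldol step is not controlled and is removed in the following dehydration, so it is left undefined.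

Step 1
Reactants: 1 2-bromo-1,3-dimethylbenzene; 2 (3-ethoxy-3-oxopropyl)zinc bromide (solution in THF)
Product: 3 ethyl 3-(2,6-dimethylphenyl)propanoate
Conditions: Pd(OAc)2 (2 mol %), SPhos (4 mol %), THF, 60 °C
Reagents that add atoms: (3-ethoxy-3-oxopropyl)zinc bromide 2, CCOC(=O)CC[Zn]Br
Why: Negishi coupling, in which the primary alkylzinc bromide transmetalates to the arylpalladium bromide and the bulky, electron-rich biarylphosphine is known to carry sp2–sp3 couplings through for aryl bromides with two ortho substituents, while the ester is inert to the organozinc.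

Step 2
Reactants: 3 ethyl 3-(2,6-dimethylphenyl)propanoate
Product: 4 ethyl 3-(3-bromo-2,6-dimethylphenyl)propanoate
Conditions: Br2 (1.0 equiv), FeBr3 (5 mol %), CH2Cl2, 0 °C, dark
Reagents that add atoms: bromine, BrBr
Why: Electrophilic aromatic bromination should go to the ring position that is ortho to one methyl and para to the other, which is far more activated than the position para to the chain and meta to both methyls, and one equivalent of bromine in the dark avoids dibromination and benzylic bromination.

Step 3
Reactants: 4 ethyl 3-(3-bromo-2,6-dimethylphenyl)propanoate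
Product: 6 3-(3-acetoxy-2,6-dimethylphenyl)propanoic acid, via dipotassium phenoxide carboxylate 5 (not isolated)
Conditions: Pd2(dba)3 (1 mol %), tBuXPhos (4 mol %), KOH (4 equiv), 1,4-dioxane/H2O, 100 °C; then 0 °C, Ac2O; then aq. HCl
Reagents that add atoms: potassium hydroxide, [K+].[OH-]; acetic anhydride, CC(=O)OC(C)=O
Why: Palladium-catalysed hydroxylation of the aryl bromide with hydroxide (Buchwald–Hartwig-type C–O coupling) tolerates the ortho methyl group, the hot hydroxide saponifies the ethyl ester in the same pot, and the phenoxide is then acetylated by Ac2O in cold aqueous base (Schotten–Baumann acetylation) while the carboxylate returns as the free acid on acidification.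

Step 4
Reactants: 6 3-(3-acetoxy-2,6-dimethylphenyl)propanoic acid; 7 (trimethylsilyl)diazomethane
Product: 9 3-(4-diazo-3-oxobutyl)-2,4-dimethylphenyl acetate, via acid chloride 8 (not isolated)
Conditions: (COCl)2, DMF (cat.), CH2Cl2, 0 °C to rt; evaporate; then TMSCHN2 (2.2 equiv), THF/MeCN, 0 °C to rt
Reagents that add atoms: (trimethylsilyl)diazomethane 7, C[Si](C)(C)C=[N+]=[N-] (oxalyl chloride, O=C(Cl)C(=O)Cl, puts chlorine into 8 only)
Why: Acid chloride formation followed by C-acylation of the silyl diazomethane (the first stage of an Arndt–Eistert sequence) should give the diazoketone after loss of the silyl group, and the aryl acetate keeps the phenol from being acylated by the acid chloride.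

Step 5
Reactants: 9 3-(4-diazo-3-oxobutyl)-2,4-dimethylphenyl acetate
Product: 10 1-diazo-4-(3-hydroxy-2,6-dimethylphenyl)butan-2-one
Conditions: K2CO3 (0.2 equiv), MeOH, 0 °C
Reagents that add atoms: none
Why: Base-catalysed methanolysis (transesterification) of an aryl acetate is fast at 0 °C because phenoxide is a good leaving group, whereas α-diazoketones are stable to mild base.

Step 6
Reactants: 10 1-diazo-4-(3-hydroxy-2,6-dimethylphenyl)butan-2-one
Product: 12 (4aS)-1,4a-dimethyl-4a,5,7,8-tetrahydronaphthalene-2,6-dione [(10S)-11,12,13-trinoreudesma-1,4-diene-3,8-dione, 10β-methyl], via α-keto diazonium ion 11 (not isolated)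
Conditions: 3,3'-bis(2,4,6-triisopropylphenyl)-1,1'-binaphthyl-2,2'-diyl N-triflylphosphoramide (10 mol %, the enantiomer that gives (4aS)-12), toluene/CH2Cl2, −60 to −30 °C, slow addition of 10 (0.01 M)
Reagents that add atoms: none
Why: Proposed new method: the strong chiral Brønsted acid protonates the diazo carbon (C9) of 10 to give the α-keto diazonium ion 11, whose counter-anion stays hydrogen-bonded to the phenol hydroxyl; the arene carbon para to oxygen (C10) then displaces N2 from C9, and the O-protonated dienone returns the proton to the anion, which frees the catalyst. The closest known reaction type is the racemic CF3CO2H- or BF3-promoted aryl-participation cyclization of phenolic 1-diazo-4-arylbutan-2-ones to fused cyclohexadienones, together with chiral phosphoric acid-controlled dearomatizations of phenols and naphthols by external electrophiles; new here is the use of a chiral acid to choose the arene face in the diazoketone closure. Ring B closes in a 6-exo-tet mode, with the departing N2 outside the new ring. The only new stereocenter, the quaternary C10, is set by the chiral phosphoramidate anion, which is held at two points (ion pair at C9, hydrogen bond at the C3 oxygen) so that the tether should fold over one face of the arene only. The step needs para (C10) over ortho (C4) attack, and the substrate secures this because both closures are six-membered but the para carbon is the more nucleophilic and less crowded site and its methyl group blocks rearomatization, while O-alkylation would need an eight-membered ring. An N-triflyl phosphoramide is chosen over a phosphoric acid because the racemic reaction needs an acid at least as strong as CF3CO2H and because its shielded, weakly nucleophilic anion should resist alkylation by the diazonium ion.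

Step 7
Reactants: 12 (4aS)-1,4a-dimethyl-4a,5,7,8-tetrahydronaphthalene-2,6-dione
Product: 13 (4aR)-1,4a-dimethyl-3,4,4a,5,7,8-hexahydronaphthalene-2,6-dione [(10R)-11,12,13-trinoreudesm-4-ene-3,8-dione; same spatial arrangement at C10, descriptor changed by priority only]
Conditions: RhCl(PPh3)3 (5 mol %), H2 (1 atm), toluene/EtOH, rt
Reagents that add atoms: none
Why: Homogeneous hydrogenation with this rhodium complex is known to saturate only the disubstituted C1=C2 bond of cross-conjugated 1,4-dien-3-ones and to leave the tetrasubstituted C4=C5 bond and both ketones untouched, so no stereocenter is affected.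

Step 8
Reactants: 13 (10R)-11,12,13-trinoreudesm-4-ene-3,8-dione
Product: 15 (4S,5R,10R)-4-hydroxy-11,12,13-trinoreudesmane-3,8-dione (4α-OH, 4β-methyl, 5α-H, trans-decalin), via 4α-hydroperoxide 14 (not isolated)
Conditions: Mn(dpm)3 (10 mol %; dpm = dipivaloylmethanate), PhSiH3, O2 (1 atm), iPrOH/CH2Cl2, 0 °C to rt; then P(OEt)3
Reagents that add atoms: dioxygen, O=O
Why: Mukaiyama-type reductive α-hydroxylation of an enone (hydrogen-atom transfer from a manganese hydride to C5, capture of the C4 α-keto radical by O2, phosphite reduction of the hydroperoxide), in which hydrogen and oxygen should both enter from the α-face, opposite the axial C10 methyl, to give the trans ring fusion (5α-H) and the equatorial 4α-hydroxyl.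

Step 9
Reactants: 15 (4S,5R,10R)-4-hydroxy-11,12,13-trinoreudesmane-3,8-dione
Product: 16 (3S,4S,5R,10R)-3,4-dihydroxy-11,12,13-trinoreudesman-8-one (3β-OH, 4α-OH)
Conditions: Me4NBH(OAc)3, MeCN/AcOH, −20 °C
Reagents that add atoms: none
Why: Hydroxyl-directed triacetoxyborohydride reduction (the reagent of the Evans–Saksena reduction) reduces only the ketone next to the hydroxyl that binds boron, so C8 is spared, and internal delivery together with the usual axial attack from the α-face should give the equatorial 3β-alcohol trans to the 4α-hydroxyl.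

Step 10
Reactants: 16 (3S,4S,5R,10R)-3,4-dihydroxy-11,12,13-trinoreudesman-8-one; 17 (R)-2-methylbutanoic acid
Product: 18 (3S,4S,5R,10R)-4-hydroxy-8-oxo-11,12,13-trinoreudesman-3-yl (2R)-2-methylbutanoate
Conditions: DCC, DMAP (cat.), CH2Cl2, 0 °C to rt
Reagents that add atoms: (R)-2-methylbutanoic acid 17, CC[C@@H](C)C(=O)O
Why: Steglich esterification acylates only the secondary 3β-hydroxyl, since the tertiary 4α-hydroxyl is inert under carbodiimide/DMAP conditions, and the α-center of the acyl group is not enolized under these mild conditions.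

Step 11
Reactants: 18 (3S,4S,5R,10R)-4-hydroxy-8-oxo-11,12,13-trinoreudesman-3-yl (2R)-2-methylbutanoate; 19 acetone
Product: 21 (3S,4S,5R,10R)-4,11-dihydroxy-8-oxoeudesman-3-yl (2R)-2-methylbutanoate (C7 epimers), via bis(trimethylsilyl) enol ether 20 (not isolated)
Conditions: TMSOTf, Et3N, CH2Cl2, 0 °C; evaporate, pentane, filter; then acetone, TiCl4, CH2Cl2, −78 °C; aq. HCl/THF work-up
Reagents that add atoms: acetone 19, CC(C)=O (TMSOTf, C[Si](C)(C)OS(=O)(=O)C(F)(F)F, puts silicon into 20 only)
Why: Silylation gives the Δ7 silyl enol ether, because enolization away from the neopentyl C9 is both the kinetic and the thermodynamic direction in a trans-fused ring B, and caps the 4-hydroxyl, and the Mukaiyama aldol addition to TiCl4-activated acetone then forms the C7–C11 bond without a strong base that could epimerize the ester.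

Step 12
Reactants: 21 (3S,4S,5R,10R)-4,11-dihydroxy-8-oxoeudesman-3-yl (2R)-2-methylbutanoate
Product: 22 (3S,4S,5R,10R)-4-hydroxy-8-oxoeudesm-7(11)-en-3-yl (2R)-2-methylbutanoate
Conditions: TsOH·H2O (10 mol %), toluene, 60 °C
Reagents that add atoms: none
Why: Acid-catalysed dehydration of the β-hydroxy ketone through its enol (aldol condensation) should be much faster than ionization of the isolated tertiary 4-hydroxyl, which is deactivated by the neighbouring acyloxy group, and the acid also equilibrates any isopropenyl isomer to the conjugated isopropylidene ketone.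

Step 13
Reactants: 22 (3S,4S,5R,10R)-4-hydroxy-8-oxoeudesm-7(11)-en-3-yl (2R)-2-methylbutanoate
Product: 24 (3S,4S,5R,10R)-4,11-dihydroxy-8-oxoeudesm-6-en-3-yl (2R)-2-methylbutanoate (3β-acyloxy, 4α-OH, 5α-H, 10β-methyl; the target), via 11-hydroperoxide 23 (not isolated)
Conditions: O2, visible light, tetraphenylporphyrin (cat.), CH2Cl2, 0 °C; then PPh3
Reagents that add atoms: dioxygen, O=O
Why: Schenck ene reaction of singlet oxygen with the s-cis isopropylidene ketone, in which hydrogen is taken from the alkyl group geminal to the carbonyl (C6–H) and oxygen adds to the β-carbon C11, so that the double bond moves to C6=C7 and phosphine reduction of the tertiary hydroperoxide gives the 11-hydroxy enone without touching a stereocenter.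

Compound list
1 | 2-bromo-1,3-dimethylbenzene | Cc1cccc(C)c1Br | starting material
2 | (3-ethoxy-3-oxopropyl)zinc bromide | CCOC(=O)CC[Zn]Br | starting material
3 | ethyl 3-(2,6-dimethylphenyl)propanoate | CCOC(=O)CCc1c(C)cccc1C | intermediate
4 | ethyl 3-(3-bromo-2,6-dimethylphenyl)propanoate | CCOC(=O)CCc1c(C)ccc(Br)c1C | intermediate
5 | dipotassium 3-(2,6-dimethyl-3-oxidophenyl)propanoate | [K+].[K+].[O-]C(=O)CCc1c(C)ccc([O-])c1C | intermediate
6 | 3-(3-acetoxy-2,6-dimethylphenyl)propanoic acid | CC(=O)Oc1ccc(C)c(CCC(=O)O)c1C | intermediate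
7 | (trimethylsilyl)diazomethane | C[Si](C)(C)C=[N+]=[N-] | starting material
8 | 3-(3-acetoxy-2,6-dimethylphenyl)propanoyl chloride | CC(=O)Oc1ccc(C)c(CCC(=O)Cl)c1C | intermediate
9 | 3-(4-diazo-3-oxobutyl)-2,4-dimethylphenyl acetate | CC(=O)Oc1ccc(C)c(CCC(=O)C=[N+]=[N-])c1C | intermediate
10 | 1-diazo-4-(3-hydroxy-2,6-dimethylphenyl)butan-2-one | Cc1ccc(O)c(C)c1CCC(=O)C=[N+]=[N-] | intermediate
11 | 4-(3-hydroxy-2,6-dimethylphenyl)-2-oxobutane-1-diazonium ion (paired with the catalyst anion) | Cc1ccc(O)c(C)c1CCC(=O)C[N+]#N | intermediate
12 | (4aS)-1,4a-dimethyl-4a,5,7,8-tetrahydronaphthalene-2,6-dione [(10S)-11,12,13-trinoreudesma-1,4-diene-3,8-dione] | O=C1C=C[C@]2(C)CC(=O)CCC2=C1C | intermediate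
13 | (4aR)-1,4a-dimethyl-3,4,4a,5,7,8-hexahydronaphthalene-2,6-dione [(10R)-11,12,13-trinoreudesm-4-ene-3,8-dione] | O=C1CC[C@]2(C)CC(=O)CCC2=C1C | intermediate
14 | (4S,5R,10R)-4-hydroperoxy-11,12,13-trinoreudesmane-3,8-dione (4α-OOH, 5α-H) | O=C1CC[C@]2(C)CC(=O)CC[C@H]2[C@]1(C)OO | intermediate
15 | (4S,5R,10R)-4-hydroxy-11,12,13-trinoreudesmane-3,8-dione (4α-OH, 5α-H) | O=C1CC[C@]2(C)CC(=O)CC[C@H]2[C@]1(C)O | intermediate
16 | (3S,4S,5R,10R)-3,4-dihydroxy-11,12,13-trinoreudesman-8-one (3β-OH, 4α-OH, 5α-H) | O[C@H]1CC[C@]2(C)CC(=O)CC[C@H]2[C@]1(C)O | intermediate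
17 | (R)-2-methylbutanoic acid | CC[C@@H](C)C(=O)O | starting material
18 | (3S,4S,5R,10R)-4-hydroxy-8-oxo-11,12,13-trinoreudesman-3-yl (2R)-2-methylbutanoate | CC[C@@H](C)C(=O)O[C@H]1CC[C@]2(C)CC(=O)CC[C@H]2[C@]1(C)O | intermediate
19 | acetone | CC(C)=O | starting material
20 | (3S,4S,5R,10R)-4,8-bis(trimethylsilyloxy)-11,12,13-trinoreudesm-7-en-3-yl (2R)-2-methylbutanoate | CC[C@@H](C)C(=O)O[C@H]1CC[C@]2(C)CC(O[Si](C)(C)C)=CC[C@H]2[C@]1(C)O[Si](C)(C)C | intermediate
21 | (3S,4S,5R,10R)-4,11-dihydroxy-8-oxoeudesman-3-yl (2R)-2-methylbutanoate (C7 undefined) | CC[C@@H](C)C(=O)O[C@H]1CC[C@]2(C)CC(=O)C(C(C)(C)O)C[C@H]2[C@]1(C)O | intermediate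
22 | (3S,4S,5R,10R)-4-hydroxy-8-oxoeudesm-7(11)-en-3-yl (2R)-2-methylbutanoate | CC[C@@H](C)C(=O)O[C@H]1CC[C@]2(C)CC(=O)C(=C(C)C)C[C@H]2[C@]1(C)O | intermediate
23 | (3S,4S,5R,10R)-11-hydroperoxy-4-hydroxy-8-oxoeudesm-6-en-3-yl (2R)-2-methylbutanoate | CC[C@@H](C)C(=O)O[C@H]1CC[C@]2(C)CC(=O)C(C(C)(C)OO)=C[C@H]2[C@]1(C)O | intermediate
24 | (3S,4S,5R,10R)-4,11-dihydroxy-8-oxoeudesm-6-en-3-yl (2R)-2-methylbutanoate (CNP0201989.1) | CC[C@@H](C)C(=O)O[C@H]1CC[C@]2(C)CC(=O)C(C(C)(C)O)=C[C@H]2[C@]1(C)O | target

Total step count: 13
Longest linear sequence: 13 steps (1 to 24); 2, 7, 17 and 19 are bought.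

Steps most likely to fail

Step 6 (the step with the proposed new method). The chiral acid may give poor facial selectivity, may be consumed by alkylation of its anion, or may be too slow at low temperature, so that intermolecular O-alkylation takes over. The fallback gives up catalytic induction for the known racemic closure and a resolution. It sets out from 10: treatment with CF3CO2H in CH2Cl2 at −20 °C should give racemic 1,4a-dimethyl-4a,5,7,8-tetrahydronaphthalene-2,6-dione F1. Preparative chromatography on a chiral stationary phase (cellulose tris(3,5-dimethylphenylcarbamate)) should separate it into the (4aS)-enantiomer, which is 12 and re-enters the route at step 7, and (4aR)-1,4a-dimethyl-4a,5,7,8-tetrahydronaphthalene-2,6-dione F2, which is discarded.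

Step 8. Hydrogen-atom transfer to the fully substituted C4=C5 bond may be slow, the C4 radical may be reduced instead of oxygenated, or oxygen may enter from both faces. The fallback separates reduction and oxygenation by classical enolate chemistry. It sets out from 13: selective ketalization of the saturated C8 ketone (ethylene glycol, TsOH, toluene, reflux with water removal) should give (10R)-8,8-(ethylenedioxy)-11,12,13-trinoreudesm-4-en-3-one F3. Birch-type reduction of the enone with Li in NH3/THF and trapping of the C3 enolate with Me3SiCl/Et3N should give the trans-fused (5R,10R)-8,8-(ethylenedioxy)-3-(trimethylsilyloxy)-11,12,13-trinoreudesm-3-ene F4. Rubottom oxidation with mCPBA (NaHCO3, CH2Cl2, −20 °C) should epoxidize the enol ether from the α-face, and work-up with aqueous HCl in THF should remove the silyl group and the dioxolane to return 15.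

Step 13. Singlet oxygen may react sluggishly with the electron-poor alkene or abstract hydrogen from the C12/C13 methyl groups instead of C6. The fallback builds the hydroxy enone without the isopropylidene ketone, by an addition–aldol–elimination sequence that replaces steps 11 to 13. It sets out from 20, which is isolated for this purpose. Saegusa–Ito oxidation with Pd(OAc)2 in MeCN should give (3S,4S,5R,10R)-8-oxo-4-(trimethylsilyloxy)-11,12,13-trinoreudesm-6-en-3-yl (2R)-2-methylbutanoate F5. Conjugate addition of PhSeSiMe3 (TMSOTf cat., CH2Cl2, −78 °C) should give the 6-(phenylselanyl)-4,8-bis(trimethylsilyloxy)-11,12,13-trinoreudesm-7-en-3-yl ester F6. Mukaiyama aldol addition to acetone (TiCl4, −78 °C, acidic work-up) should give the 4,11-dihydroxy-8-oxo-6-(phenylselanyl)eudesman-3-yl ester F7. Oxidation with H2O2/pyridine and syn-elimination of the selenoxide toward C7 should give 24.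

Further compounds
F1 | step 6 | racemic 1,4a-dimethyl-4a,5,7,8-tetrahydronaphthalene-2,6-dione | O=C1C=CC2(C)CC(=O)CCC2=C1C
F2 | step 6 | (4aR)-1,4a-dimethyl-4a,5,7,8-tetrahydronaphthalene-2,6-dione | O=C1C=C[C@@]2(C)CC(=O)CCC2=C1C
F3 | step 8 | (10R)-8,8-(ethylenedioxy)-11,12,13-trinoreudesm-4-en-3-one | O=C1CC[C@]2(C)CC3(OCCO3)CCC2=C1C
F4 | step 8 | (5R,10R)-8,8-(ethylenedioxy)-3-(trimethylsilyloxy)-11,12,13-trinoreudesm-3-ene | CC1=C(O[Si](C)(C)C)CC[C@]2(C)CC3(OCCO3)CC[C@@H]12
F5 | step 13 | (3S,4S,5R,10R)-8-oxo-4-(trimethylsilyloxy)-11,12,13-trinoreudesm-6-en-3-yl (2R)-2-methylbutanoate | CC[C@@H](C)C(=O)O[C@H]1CC[C@]2(C)CC(=O)C=C[C@H]2[C@]1(C)O[Si](C)(C)C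
F6 | step 13 | (3S,4S,5R,10R)-6-(phenylselanyl)-4,8-bis(trimethylsilyloxy)-11,12,13-trinoreudesm-7-en-3-yl (2R)-2-methylbutanoate (C6 undefined) | CC[C@@H](C)C(=O)O[C@H]1CC[C@]2(C)CC(O[Si](C)(C)C)=CC([Se]c3ccccc3)[C@H]2[C@]1(C)O[Si](C)(C)C
F7 | step 13 | (3S,4S,5R,10R)-4,11-dihydroxy-8-oxo-6-(phenylselanyl)eudesman-3-yl (2R)-2-methylbutanoate (C6 and C7 undefined) | CC[C@@H](C)C(=O)O[C@H]1CC[C@]2(C)CC(=O)C(C(C)(C)O)C([Se]c3ccccc3)[C@H]2[C@]1(C)O
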